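**Plan**

1. Numbering: ring A = C1–C5 + C10, ring B = C5–C10, C11 = formyl carbon on C9, C12 = formyl carbon on C8. Ring B is a cyclohexene whose C7=C8 bond lies opposite the C5–C10 bond, so C5–C6 and C9–C10 are cut together as a [4+2]. C1 (on C10) and C11 (on C9) are 1,4-related oxygenated carbons, so a C1-carboxyl/C11-O ester tethers an acyclic (E)-C5=C10 enoate to the C6=C7–C8=C9 diene. This gives the trans Me/H fusion that a ring A cyclohexenone dienophile could not.
2. Further cuts: C1–C2 (together with C3–Cl and C1–OH) by a chloro-Prins closure of ring A; C5=C10 by Horner–Wadsworth–Emmons olefination; the C4–C5 bond by copper-catalysed enantioselective allylic substitution.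
3. Forward: the two fragments are joined by esterification and olefination; the key step makes ring B plus a temporary trans-fused γ-lactone; the lactone is opened to the C1 aldehyde; ring A is closed; the side chain is finished by cross-metathesis; C12 is oxidised and C11 unveiled.
4. Stereochemistry: C4 from the allylic-substitution catalyst. C5, C9 and C10 from the (E)-dienophile, the exo tether mode and a carbinol centre at C11 taken from a sugar-derived butenolide (chiral pool; it also supplies C8, C9, C11, C12 and one sacrificial carbon, called C13 here). C1 and C3 from the chair Prins transition state. The helper centre and C13 are removed by glycol cleavage at the end.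

Key step: step 12

Remark: the distal side-chain alkene is carried as a terminal but-3-enyl group until ring A is closed, because a trisubstituted alkene would compete with the vinyl group for the activated C1 aldehyde. Compounds 1, 7, 14 and the named reagents are taken as commercial. The phosphonate carbon of 15 is a mixture of epimers of no consequence. TBS = tert-butyldimethylsilyl, TBDPS = tert-butyldiphenylsilyl, pin = pinacolato.

**Route**

Step 1
Reactants: 1 hex-1-en-5-yne
Product: 2 (2E)-3-methylhepta-2,6-dien-1-ol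
Conditions: AlMe3 (2 equiv), Cp2ZrCl2 (20 mol %), CH2Cl2, 0 °C → rt; then n-BuLi, THF, −78 °C; (CH2O)n, → rt; aq. HCl
Reagents that add atoms: trimethylaluminium (C[Al](C)C); formaldehyde from paraformaldehyde (C=O)
Why: Zirconium-catalysed syn-carboalumination of the terminal alkyne (Negishi carboalumination) followed by hydroxymethylation of the alkenyl aluminate should give only the E-trisubstituted allylic alcohol, the terminal alkene being inert.

Step 2
Reactants: 2 (2E)-3-methylhepta-2,6-dien-1-ol
Product: 3 diethyl (2E)-3-methylhepta-2,6-dien-1-yl phosphate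
Conditions: ClP(O)(OEt)2, Et3N, DMAP (cat.), CH2Cl2, 0 °C
Reagents that add atoms: diethyl chlorophosphate (CCOP(=O)(Cl)OCC)
Why: Phosphorylation of the primary allylic alcohol gives the leaving group needed for the allylic substitution.

Step 3
Reactants: 3 diethyl (2E)-3-methylhepta-2,6-dien-1-yl phosphate
Product: 5 (2R)-2-ethenyl-2-methylhex-5-en-1-ol, via homoallyl boronate 4 (not isolated)
Conditions: CH2(Bpin)2 (1.5 equiv), CuCl (5 mol %), chiral sulfonate-bearing imidazolinium salt (carbene precursor, 5.5 mol %, the enantiomer that gives R), NaOMe (1.5 equiv), THF, 22 °C; then aq. NaOH, H2O2, 0 °C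
Reagents that add atoms: bis[(pinacolato)boryl]methane (CC1(C)OB(CB2OC(C)(C)C(C)(C)O2)OC1(C)C); hydrogen peroxide (OO)
Why: Copper-catalysed enantioselective SN2' allylic substitution with the boron-stabilised CH2B(pin) nucleophile should attack the γ-carbon of the E-allylic phosphate under control of the chiral N-heterocyclic carbene ligand and so set the quaternary C4 centre (R), after which oxidation of the C–B bond with retention gives the alcohol.

Step 4
Reactants: 5 (2R)-2-ethenyl-2-methylhex-5-en-1-ol
Product: 6 (2R)-2-ethenyl-2-methylhex-5-enal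
Conditions: Dess–Martin periodinane, CH2Cl2, 0 °C → rt
Reagents that add atoms: none
Why: Dess–Martin oxidation of the neopentyl-type primary alcohol gives the aldehyde, which has no α-hydrogen and so cannot epimerise.

Step 5
Reactants: 7 (5S)-5-(hydroxymethyl)furan-2(5H)-one
Product: 8 (5S)-5-{[(tert-butyldiphenylsilyl)oxy]methyl}furan-2(5H)-one
Conditions: TBDPSCl, imidazole, CH2Cl2, 0 °C → rt
Reagents that add atoms: tert-butyl(chloro)diphenylsilane (CC(C)(C)[Si](Cl)(c1ccccc1)c1ccccc1)
Why: Standard silylation of the primary alcohol protects the oxygen on the sacrificial carbon C13.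

Step 6
Reactants: 8 (5S)-5-{[(tert-butyldiphenylsilyl)oxy]methyl}furan-2(5H)-one
Product: 10 (5S)-3-bromo-5-{[(tert-butyldiphenylsilyl)oxy]methyl}furan-2(5H)-one, via dibromo lactone 9 (not isolated)
Conditions: Br2, CH2Cl2, 0 °C → rt; then Et3N, 0 °C
Reagents that add atoms: bromine (BrBr)
Why: Bromine addition to the butenolide alkene and loss of HBr with triethylamine (bromination–dehydrobromination) should give the α-bromo butenolide, the short exposure to base at 0 °C leaving the γ-stereocentre untouched.

Step 7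
Reactants: 10 (5S)-3-bromo-5-{[(tert-butyldiphenylsilyl)oxy]methyl}furan-2(5H)-one
Product: 11 (2S,3E)-4-bromo-1-[(tert-butyldiphenylsilyl)oxy]pent-3-ene-2,5-diol
Conditions: i-Bu2AlH (3.5 equiv), CH2Cl2, −78 → −20 °C; aq. Rochelle salt
Reagents that add atoms: none
Why: DIBAL-H 1,2-reduction of the lactone through the lactol gives the ene-diol, whose cis relationship of the two oxygenated carbons (C11 and C12) is inherited from the ring.

Step 8
Reactants: 11 (2S,3E)-4-bromo-1-[(tert-butyldiphenylsilyl)oxy]pent-3-ene-2,5-diol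
Product: 12 (2S,3E)-4-bromo-5-[(tert-butyldimethylsilyl)oxy]-1-[(tert-butyldiphenylsilyl)oxy]pent-3-en-2-ol
Conditions: TBSCl (1.05 equiv), imidazole, CH2Cl2, −20 °C
Reagents that add atoms: tert-butyl(chloro)dimethylsilane (CC(C)(C)[Si](C)(C)Cl)
Why: Silylation at low temperature discriminates the primary allylic hydroxyl (C12) from the secondary one (C11).

Step 9
Reactants: 12 (2S,3E)-4-bromo-5-[(tert-butyldimethylsilyl)oxy]-1-[(tert-butyldiphenylsilyl)oxy]pent-3-en-2-ol
Product: 13 (2S,3Z)-4-{[(tert-butyldimethylsilyl)oxy]methyl}-1-[(tert-butyldiphenylsilyl)oxy]hexa-3,5-dien-2-ol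
Conditions: tributyl(vinyl)stannane, Pd(PPh3)4 (5 mol %), CuI (10 mol %), DMF, 60 °C
Reagents that add atoms: tributyl(ethenyl)stannane (C=C[Sn](CCCC)(CCCC)CCCC)
Why: Stille coupling of the alkenyl bromide proceeds with retention of geometry and gives the diene with C11 trans to the new vinyl group (E diene terminus).

Step 10
Reactants: 13 (2S,3Z)-4-{[(tert-butyldimethylsilyl)oxy]methyl}-1-[(tert-butyldiphenylsilyl)oxy]hexa-3,5-dien-2-ol; 14 2-(diethoxyphosphoryl)propanoic acid
Product: 15 phosphonate ester of dienol 13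
Conditions: DCC, DMAP (cat.), CH2Cl2, 0 °C → rt
Reagents that add atoms: none
Why: Steglich esterification joins the carbinol oxygen (the future tether oxygen on C11) to the phosphonate acid that carries C1, C10 and the C10 methyl.

Step 11
Reactants: 15 phosphonate ester of dienol 13; 6 (2R)-2-ethenyl-2-methylhex-5-enal
Product: 16 dienyl (2E,4R)-4-ethenyl-2,4-dimethylocta-2,7-dienoate
Conditions: NaH, THF, 0 °C → rt
Reagents that add atoms: none
Why: Horner–Wadsworth–Emmons olefination of the α-methyl phosphonate with the non-enolisable, α-branched aldehyde should give mainly the E-trisubstituted enoate (C1 trans to C4), the geometry that later becomes the trans ring fusion.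

Step 12
Reactants: 16 dienyl (2E,4R)-4-ethenyl-2,4-dimethylocta-2,7-dienoate
Product: 17 trans-fused bicyclic γ-lactone (ring B formed)
Conditions: BHT (10 mol %), 1,2-dichlorobenzene (0.01 M), 180 °C, sealed tube
Reagents that add atoms: none
Why: This is a thermal, concerted, suprafacial [4+2] cycloaddition of an ester-tethered 1,3,8-nonatriene, the intramolecular Diels–Alder reaction of a pentadienyl acrylate-type ester, run hot because the tiglate-like dienophile is hindered. Ring B closes as a six-membered carbocycle by the cycloaddition (C5–C6 and C9–C10 formed together), and the γ-lactone closes as the five-membered tether ring, trans-fused, through the transition state with the ester carbonyl exo. The E geometry of C5=C10 is transferred suprafacially, so 10-Me and 5-H end up trans (the later trans-decalin), and the E diene terminus with the exo carbonyl places C11 cis to the C10 methyl (9α-H). The absolute sense comes from the C11 carbinol centre: A(1,3) strain with the C8 CH2OTBS group holds C11–H in the diene plane, so the ester oxygen delivers the dienophile to one diene face while the CH2OTBDPS group points away. The step needs exo over endo selectivity and face selectivity; the C8 substituent (which destabilises the endo, cis-fused mode) and the C11 centre should secure them, and the three-atom tether fixes the regiochemistry. The isolated vinyl and butenyl alkenes are unactivated and out of reach, and the quaternary C4 centre is a spectator.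

Step 13
Reactants: 17 trans-fused bicyclic γ-lactone
Product: 19 TBS-protected Weinreb amide, via hydroxy amide 18 (not isolated)
Conditions: Me(MeO)NH·HCl (3 equiv), i-PrMgCl (6 equiv), THF, −20 → 0 °C; aq. NH4Cl; crude product, TBSOTf, 2,6-lutidine, CH2Cl2, −78 → 0 °C
Reagents that add atoms: N,O-dimethylhydroxylamine hydrochloride (CNOC.Cl); tert-butyldimethylsilyl trifluoromethanesulfonate (CC(C)(C)[Si](C)(C)OS(=O)(=O)C(F)(F)F)
Why: Aminolysis of the γ-lactone with the magnesium amide of N,O-dimethylhydroxylamine (Weinreb amide formation) frees the C11 hydroxyl, which is silylated in the crude product before it can relactonise.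

Step 14
Reactants: 19 TBS-protected Weinreb amide
Product: 20 C1 aldehyde
Conditions: i-Bu2AlH, THF, −78 → 0 °C; aq. Rochelle salt
Reagents that add atoms: none
Why: DIBAL-H reduction of the Weinreb amide stops at the aldehyde through the chelated tetrahedral intermediate, and the quaternary C10 excludes epimerisation.

Step 15
Reactants: 20 C1 aldehyde
Product: 21 3β-chloro-1α-hydroxy trans-decalin (ring A closed)
Conditions: SnCl4 (2.5 equiv), CH2Cl2, −78 → −30 °C; aq. NaHCO3
Reagents that add atoms: tin tetrachloride (Cl[Sn](Cl)(Cl)Cl)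
Why: Lewis acid-promoted Prins cyclisation of the δ,ε-unsaturated aldehyde to a 1,3-chlorohydrin: the vinyl terminus C2 attacks the SnCl4-bound C1 aldehyde through a six-membered chair (no ene path, since C4 has no hydrogen) while chloride from SnCl5− adds to C3 anti to the forming C1–C2 bond, which makes the chlorine equatorial (3β), and the aldehyde oxygen takes the axial position (1α-OH) because the equatorial one collides with the C9 side chain.

Step 16
Reactants: 21 3β-chloro-1α-hydroxy trans-decalin
Product: 22 homoprenyl chlorohydrin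
Conditions: 2-methylbut-2-ene (excess), second-generation Grubbs catalyst RuCl2(PCy3)(H2IMes)(=CHPh) (5 mol %), CH2Cl2, 40 °C, sealed
Reagents that add atoms: 2-methylbut-2-ene (CC=C(C)C)
Why: Olefin cross-metathesis of the only terminal alkene with excess 2-methylbut-2-ene installs the isopropylidene end, the trisubstituted ring alkene being unreactive.

Step 17
Reactants: 22 homoprenyl chlorohydrin
Product: 23 C12 allylic alcohol
Conditions: PPTS (20 mol %), MeOH, 0 °C → rt
Reagents that add atoms: none
Why: Acid-catalysed methanolysis removes the primary allylic TBS ether faster than the secondary TBS and the TBDPS ethers.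

Step 18
Reactants: 23 C12 allylic alcohol
Product: 24 C12 enal
Conditions: MnO2 (20 equiv), CH2Cl2, rt
Reagents that add atoms: none
Why: MnO2 oxidises only the allylic primary alcohol, so the free secondary C1 hydroxyl needs no protection.

Step 19
Reactants: 24 C12 enal
Product: 25 C11,C13 diol
Conditions: HF·pyridine, excess pyridine, THF, 0 °C → rt
Reagents that add atoms: none
Why: Fluoride-mediated desilylation under buffered acidic conditions frees the C11 glycol while avoiding base, which could trigger Grob-type fragmentation of the 1,3-chlorohydrin.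

Step 20
Reactants: 25 C11,C13 diol
Product: 26 target dialdehyde
Conditions: NaIO4, THF/H2O (pH 7 phosphate buffer), 0 °C
Reagents that add atoms: none
Why: Periodate glycol cleavage removes the sacrificial carbon C13 and the helper stereocentre and unveils the C11 aldehyde at neutral pH, so the epimerisable C9 centre and the chlorohydrin are not disturbed.

**Compound list**

1 | hex-1-en-5-yne | C=CCCC#C | starting material
2 | (2E)-3-methylhepta-2,6-dien-1-ol | OC/C=C(\C)CCC=C | intermediate
3 | diethyl (2E)-3-methylhepta-2,6-dien-1-yl phosphate | CCOP(=O)(OCC)OC/C=C(\C)CCC=C | intermediate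
4 | 2-[(2R)-2-ethenyl-2-methylhex-5-en-1-yl]-4,4,5,5-tetramethyl-1,3,2-dioxaborolane (not isolated) | CC1(C)OB(C[C@@](C)(C=C)CCC=C)OC1(C)C | intermediate
5 | (2R)-2-ethenyl-2-methylhex-5-en-1-ol | OC[C@@](C)(C=C)CCC=C | intermediate
6 | (2R)-2-ethenyl-2-methylhex-5-enal | O=C[C@@](C)(C=C)CCC=C | intermediate
7 | (5S)-5-(hydroxymethyl)furan-2(5H)-one | OC[C@H]1OC(=O)C=C1 | starting material
8 | (5S)-5-{[(tert-butyldiphenylsilyl)oxy]methyl}furan-2(5H)-one | CC(C)(C)[Si](c1ccccc1)(c1ccccc1)OC[C@H]1OC(=O)C=C1 | intermediate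
9 | 3,4-dibromo-5-{[(tert-butyldiphenylsilyl)oxy]methyl}oxolan-2-one, C5 as in 8, bromine-bearing carbons undefined (not isolated) | CC(C)(C)[Si](c1ccccc1)(c1ccccc1)OC[C@H]1OC(=O)C(Br)C1Br | intermediate
10 | (5S)-3-bromo-5-{[(tert-butyldiphenylsilyl)oxy]methyl}furan-2(5H)-one | CC(C)(C)[Si](c1ccccc1)(c1ccccc1)OC[C@H]1OC(=O)C(Br)=C1 | intermediate
11 | (2S,3E)-4-bromo-1-[(tert-butyldiphenylsilyl)oxy]pent-3-ene-2,5-diol | OC/C(Br)=C\[C@H](O)CO[Si](c1ccccc1)(c1ccccc1)C(C)(C)C | intermediate
12 | (2S,3E)-4-bromo-5-[(tert-butyldimethylsilyl)oxy]-1-[(tert-butyldiphenylsilyl)oxy]pent-3-en-2-ol | CC(C)(C)[Si](C)(C)OC/C(Br)=C\[C@H](O)CO[Si](c1ccccc1)(c1ccccc1)C(C)(C)C | intermediate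
13 | (2S,3Z)-4-{[(tert-butyldimethylsilyl)oxy]methyl}-1-[(tert-butyldiphenylsilyl)oxy]hexa-3,5-dien-2-ol (carbinol carbon = C11; C11 trans to the vinyl group) | C=C/C(CO[Si](C)(C)C(C)(C)C)=C/[C@H](O)CO[Si](c1ccccc1)(c1ccccc1)C(C)(C)C | intermediate
14 | 2-(diethoxyphosphoryl)propanoic acid (racemic) | CCOP(=O)(OCC)C(C)C(=O)O | starting material
15 | (2S,3Z)-4-{[(tert-butyldimethylsilyl)oxy]methyl}-1-[(tert-butyldiphenylsilyl)oxy]hexa-3,5-dien-2-yl 2-(diethoxyphosphoryl)propanoate (epimers at the phosphonate carbon) | CCOP(=O)(OCC)C(C)C(=O)O[C@H](CO[Si](c1ccccc1)(c1ccccc1)C(C)(C)C)/C=C(CO[Si](C)(C)C(C)(C)C)/C=C | intermediate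
16 | (2S,3Z)-4-{[(tert-butyldimethylsilyl)oxy]methyl}-1-[(tert-butyldiphenylsilyl)oxy]hexa-3,5-dien-2-yl (2E,4R)-4-ethenyl-2,4-dimethylocta-2,7-dienoate | C=CCC[C@](C)(C=C)/C=C(\C)C(=O)O[C@H](CO[Si](c1ccccc1)(c1ccccc1)C(C)(C)C)/C=C(CO[Si](C)(C)C(C)(C)C)/C=C | intermediate
17 | (3S)-3-{[(tert-butyldiphenylsilyl)oxy]methyl}-4-{[(tert-butyldimethylsilyl)oxy]methyl}-7a-methyl-7-[(3R)-3-methylhepta-1,6-dien-3-yl]-3a,6,7,7a-tetrahydro-2-benzofuran-1(3H)-one, trans-fused; target numbering: 10β-Me, 9α-H, 5α-H, lactone C1(=O)–O–C11 | C=CCC[C@](C)(C=C)[C@@H]1CC=C(CO[Si](C)(C)C(C)(C)C)[C@@H]2[C@@H](CO[Si](c3ccccc3)(c3ccccc3)C(C)(C)C)OC(=O)[C@@]12C | intermediate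
18 | ring-opened hydroxy amide: ring B cyclohexene with C10 (β-Me, CON(OMe)Me), C9 β-[(1S)-2-(TBDPS-oxy)-1-hydroxyethyl], C8 CH2OTBS, C5 β-[(3R)-3-methylhepta-1,6-dien-3-yl] (not isolated) | C=CCC[C@](C)(C=C)[C@@H]1CC=C(CO[Si](C)(C)C(C)(C)C)[C@H]([C@@H](CO[Si](c2ccccc2)(c2ccccc2)C(C)(C)C)O)[C@@]1(C)C(=O)N(C)OC | intermediate
19 | C11 TBS ether of 18 | C=CCC[C@](C)(C=C)[C@@H]1CC=C(CO[Si](C)(C)C(C)(C)C)[C@H]([C@@H](CO[Si](c2ccccc2)(c2ccccc2)C(C)(C)C)O[Si](C)(C)C(C)(C)C)[C@@]1(C)C(=O)N(C)OC | intermediate
20 | aldehyde corresponding to 19 (C1 formyl on C10) | C=CCC[C@](C)(C=C)[C@@H]1CC=C(CO[Si](C)(C)C(C)(C)C)[C@H]([C@@H](CO[Si](c2ccccc2)(c2ccccc2)C(C)(C)C)O[Si](C)(C)C(C)(C)C)[C@@]1(C)C=O | intermediate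
21 | trans-decalin chlorohydrin: 1α-OH, 3β-Cl, 4β-Me, 4α-but-3-enyl, 5α-H, 10β-Me, Δ7, 8-CH2OTBS, 9β-[(1S)-1-(TBS-oxy)-2-(TBDPS-oxy)ethyl] | C=CCC[C@]1(C)[C@@H](Cl)C[C@H](O)[C@]2(C)[C@@H]([C@@H](CO[Si](c3ccccc3)(c3ccccc3)C(C)(C)C)O[Si](C)(C)C(C)(C)C)C(CO[Si](C)(C)C(C)(C)C)=CC[C@@H]12 | intermediate
22 | as 21 with 4α-(4-methylpent-3-enyl) | CC(C)=CCC[C@]1(C)[C@@H](Cl)C[C@H](O)[C@]2(C)[C@@H]([C@@H](CO[Si](c3ccccc3)(c3ccccc3)C(C)(C)C)O[Si](C)(C)C(C)(C)C)C(CO[Si](C)(C)C(C)(C)C)=CC[C@@H]12 | intermediate
23 | as 22 with free C12 hydroxyl (8-CH2OH) | CC(C)=CCC[C@]1(C)[C@@H](Cl)C[C@H](O)[C@]2(C)[C@@H]([C@@H](CO[Si](c3ccccc3)(c3ccccc3)C(C)(C)C)O[Si](C)(C)C(C)(C)C)C(CO)=CC[C@@H]12 | intermediate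
24 | as 23 with C12 formyl (enal) | CC(C)=CCC[C@]1(C)[C@@H](Cl)C[C@H](O)[C@]2(C)[C@@H]([C@@H](CO[Si](c3ccccc3)(c3ccccc3)C(C)(C)C)O[Si](C)(C)C(C)(C)C)C(C=O)=CC[C@@H]12 | intermediate
25 | as 24 with 9β-[(1S)-1,2-dihydroxyethyl] | CC(C)=CCC[C@]1(C)[C@@H](Cl)C[C@H](O)[C@]2(C)[C@@H]([C@@H](CO)O)C(C=O)=CC[C@@H]12 | intermediate
26 | CNP0155449.1: 3β-chloro-1α-hydroxy-4β,10β-dimethyl-4α-(4-methylpent-3-enyl) trans-decal-7-ene-11,12-dial (5α-H, 9α-H) | CC(C)=CCC[C@]1(C)[C@@H](Cl)C[C@H](O)[C@]2(C)[C@@H](C=O)C(C=O)=CC[C@@H]12 | target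

**Step count and risks**

Total steps: 20. Longest linear sequence: 16 steps (7 → 26, steps 5–20); the aldehyde branch (1 → 6, steps 1–4) joins at step 11.

Most likely to fail:

Step 15 (Prins closure of ring A). What may go wrong: chloride delivery from the tin alkoxide on the same face as the new C–C bond (giving the axial 3α-chloride), a 1,2-alkyl shift in the developing C3 cation next to the quaternary C4, or simply no reaction of the poorly nucleophilic vinyl group with the hindered aldehyde. Fallback, setting out from 20 and returning at 21: Pinnick oxidation (NaClO2, NaH2PO4, 2-methylbut-2-ene) gives the carboxylic acid F1, and oxalyl chloride with catalytic DMF gives the acid chloride F2. SnCl4-mediated intramolecular acylation of the vinyl group with chloride capture (a stronger electrophile than the aldehyde) gives the β-chloro ketone F3, whose chloride can settle in the equatorial position through reversible loss and re-addition of HCl. Reduction of the C1 ketone with L-Selectride along the equatorial trajectory should then give the axial 1α-alcohol 21.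

Step 12 (intramolecular Diels–Alder). What may go wrong: too little reactivity of the hindered α-methyl, β-tert-alkyl enoate below the temperature at which the allylic ester decomposes, or erosion of the exo preference. Fallback, setting out from 16 and returning at 17: reductive acetylation of the ester (i-Bu2AlH, −78 °C; then pyridine, DMAP, Ac2O) gives the α-acetoxy ether F4. TMSOTf at −78 °C ionises it to the oxygen-tethered alkoxyallyl cation, a far stronger dienophile, which cyclises (ionic Diels–Alder reaction) and is recaptured by acetate to give the cyclic lactol acetate F5. Mild aqueous acid gives the lactol F6, and oxidation with TEMPO and PhI(OAc)2 returns the lactone 17.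

Step 3 (allylic substitution). What may go wrong: loss of SN2' selectivity or of enantioselectivity when the quaternary centre is formed with the diborylmethane nucleophile. Fallback, setting out from 3 and returning at 4: copper-catalysed enantioselective allylic borylation of 3 with B2pin2 (CuCl, chiral carbene ligand, NaOMe) gives the tertiary allyl boronate F7. Matteson homologation with LiCH2Cl (from ICH2Cl and n-BuLi, −78 °C), which inserts CH2 with retention, gives 4, which is oxidised to 5 as in step 3.

Further compounds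
F1 | step 15 | carboxylic acid corresponding to aldehyde 20 (CO2H on C10) | C=CCC[C@](C)(C=C)[C@@H]1CC=C(CO[Si](C)(C)C(C)(C)C)[C@H]([C@@H](CO[Si](c2ccccc2)(c2ccccc2)C(C)(C)C)O[Si](C)(C)C(C)(C)C)[C@@]1(C)C(=O)O
F2 | step 15 | acid chloride of F1 | C=CCC[C@](C)(C=C)[C@@H]1CC=C(CO[Si](C)(C)C(C)(C)C)[C@H]([C@@H](CO[Si](c2ccccc2)(c2ccccc2)C(C)(C)C)O[Si](C)(C)C(C)(C)C)[C@@]1(C)C(Cl)=O
F3 | step 15 | 3β-chloro-1-oxo trans-decalin (C1 ketone analogue of 21) | C=CCC[C@]1(C)[C@@H](Cl)CC(=O)[C@]2(C)[C@@H]([C@@H](CO[Si](c3ccccc3)(c3ccccc3)C(C)(C)C)O[Si](C)(C)C(C)(C)C)C(CO[Si](C)(C)C(C)(C)C)=CC[C@@H]12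
F4 | step 12 | α-acetoxy ether from ester 16 (C1 as CH(OAc)–O, epimers at C1) | C=CCC[C@](C)(C=C)/C=C(\C)C(OC(C)=O)O[C@H](CO[Si](c1ccccc1)(c1ccccc1)C(C)(C)C)/C=C(CO[Si](C)(C)C(C)(C)C)/C=C
F5 | step 12 | cyclised lactol acetate (17 with C1 as CH(OAc), epimers at C1) | C=CCC[C@](C)(C=C)[C@@H]1CC=C(CO[Si](C)(C)C(C)(C)C)[C@@H]2[C@@H](CO[Si](c3ccccc3)(c3ccccc3)C(C)(C)C)OC(OC(C)=O)[C@@]12C
F6 | step 12 | lactol (17 with C1 as CH(OH), epimers at C1) | C=CCC[C@](C)(C=C)[C@@H]1CC=C(CO[Si](C)(C)C(C)(C)C)[C@@H]2[C@@H](CO[Si](c3ccccc3)(c3ccccc3)C(C)(C)C)OC(O)[C@@]12C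
F7 | step 3 | 2-[(3S)-3-methylhepta-1,6-dien-3-yl]-4,4,5,5-tetramethyl-1,3,2-dioxaborolane | CC1(C)OB([C@@](C)(C=C)CCC=C)OC1(C)C
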